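**Retrosynthetic overview**

1. 13 ⇐ phenol 11: a last-step oxidative dearomatisation in MeOH makes the C-4–OMe bond and the C-1 carbonyl, turning the resorcinol-type benzene ring into the cyclohexa-2,5-dienone.
2. 11 ⇐ aryl allyl ether 9 (aromatic Claisen, C-2–allyl bond) ⇐ TIPS ether 7.
3. 7 ⇐ 2-arylpropene 4 + 4-bromoveratrole 5: a Cu–H/Pd enantioselective anti-Markovnikov hydroarylation forms the benzylic CH2–aryl bond (CH2 to C-1 of the veratrole ring) and the CH(CH3) stereocentre in one operation.
4. Enabling feature: the CH(CH3)–CH2 bridge between C-4 of the dienone ring and the veratrole ring; with the dienone ring read as its phenol this is a 1,2-diarylpropane, the hydroarylation retron of an α-methylstyrene C=CH2.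
5. 4 ⇐ 4-bromo-3-methoxyphenol 1 + isopropenyl–Bpin 3 (silylation, Suzuki); no ring is built: both six-membered rings are bought as arenes and the dienone ring takes its final form last.

Key step: step 3

Remark: locants C-1 to C-6 are those of the cyclohexa-2,5-dien-1-one of 13 and are kept for its phenol precursors; the sense of induction of the copper ligand is assumed ((R)-DTBM-SEGPHOS is written), and the (S)-ligand is used if a first run shows the opposite sense.

**Route**

Step 1
Reactants: 1 4-bromo-3-methoxyphenol
Product: 2 (4-bromo-3-methoxyphenoxy)triisopropylsilane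
Conditions: TIPSCl, imidazole, DMF, 23 °C
Reagents that add atoms: chlorotriisopropylsilane, CC(C)[Si](Cl)(C(C)C)C(C)C
Why: Imidazole-assisted silylation of a phenol; the TIPS ether removes the acidic O–H that would quench Cu–H and alkylcopper in step 3 and should survive NaOTMS better than a TBS ether.

Step 2
Reactants: 2 (4-bromo-3-methoxyphenoxy)triisopropylsilane; 3 4,4,5,5-tetramethyl-2-(prop-1-en-2-yl)-1,3,2-dioxaborolane
Product: 4 triisopropyl[3-methoxy-4-(prop-1-en-2-yl)phenoxy]silane
Conditions: Pd(OAc)2, SPhos, K3PO4, 1,4-dioxane/H2O, 80 °C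
Reagents that add atoms: none
Why: Suzuki–Miyaura coupling of an aryl bromide with an alkenyl pinacol boronate, with SPhos chosen for the electron-rich, ortho-substituted bromide.

Step 3
Reactants: 4 triisopropyl[3-methoxy-4-(prop-1-en-2-yl)phenoxy]silane; 5 4-bromo-1,2-dimethoxybenzene
Product: 7 triisopropyl{4-[(2R)-1-(3,4-dimethoxyphenyl)propan-2-yl]-3-methoxyphenoxy}silane, via alkylcopper(I) species 6 (not isolated)
Conditions: Cu(OAc)2 (cat.), (R)-DTBM-SEGPHOS (cat.), [Pd(cinnamyl)Cl]2 (cat.), BrettPhos (cat.), NaOTMS, Me2PhSiH, THF, 45 °C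
Reagents that add atoms: none
Why: The ligated Cu–H (from Cu(OAc)2, the bisphosphine and the silane) adds across the 1,1-disubstituted C=C of 4 with copper on the terminal CH2 and hydride on the internal carbon to give primary alkylcopper 6; in parallel BrettPhos–Pd(0) inserts into the C–Br bond of 5, the alkyl group passes from Cu to Pd, and reductive elimination forms the CH2–aryl bond while NaOTMS and the silane regenerate Cu–H. The closest known reaction type is the CuH/Pd dual-catalytic enantioselective anti-Markovnikov hydroarylation of 1,1-disubstituted alkenes with aryl bromides. No ring is closed. The one new stereocentre, C-2 of the propan-2-yl chain, is set in the hydrocupration by the chiral bisphosphine on copper, which distinguishes the aryl from the methyl substituent of the alkene; it lies β to the metal and is untouched by transmetalation and reductive elimination. The step needs anti-Markovnikov regioselectivity and chemoselectivity for this alkene: the ortho-methoxy group twists the aryl ring out of conjugation and a tertiary benzylic copper is sterically disfavoured, and the substrate carries no other alkene and no acidic O–H (the phenol is a TIPS ether, not yet an allyl ether).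

Step 4
Reactants: 7 triisopropyl{4-[(2R)-1-(3,4-dimethoxyphenyl)propan-2-yl]-3-methoxyphenoxy}silane
Product: 9 4-{(2R)-2-[4-(allyloxy)-2-methoxyphenyl]propyl}-1,2-dimethoxybenzene, via caesium phenoxide 8 (not isolated)
Conditions: CsF, allyl bromide, DMF, 23 → 50 °C
Reagents that add atoms: allyl bromide, C=CCBr
Why: Fluoride cleaves the aryl O–Si bond and the caesium phenoxide 8 is O-alkylated in the same flask (Williamson ether synthesis); the stereocentre is not touched.

Step 5
Reactants: 9 4-{(2R)-2-[4-(allyloxy)-2-methoxyphenyl]propyl}-1,2-dimethoxybenzene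
Product: 11 2-allyl-4-[(2R)-1-(3,4-dimethoxyphenyl)propan-2-yl]-5-methoxyphenol, via ortho-dienone 10 (not isolated)
Conditions: N,N-diethylaniline, 190 °C, sealed tube
Reagents that add atoms: none
Why: Aromatic Claisen rearrangement, a concerted [3,3] shift to an ortho carbon followed by tautomerisation of dienone 10; the ortho carbon para to the methoxy group is open whereas the other is flanked by OMe, so the allyl group should arrive at C-2, and the benzylic stereocentre is not involved.

Step 6
Reactants: 11 2-allyl-4-[(2R)-1-(3,4-dimethoxyphenyl)propan-2-yl]-5-methoxyphenol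
Product: 13 (4R)-2-allyl-4-[(2R)-1-(3,4-dimethoxyphenyl)propan-2-yl]-4,5-dimethoxycyclohexa-2,5-dien-1-one, via aryloxy-λ3-iodane 12 (not isolated)
Conditions: PhI(OAc)2, MeOH/CH2Cl2, −40 → 0 °C
Reagents that add atoms: methanol, CO
Why: Oxidative dearomatisation of a para-alkylphenol with a λ3-iodane, in which ligand exchange gives 12 and methanol attacks the para carbon C-4 with loss of PhI and AcOH; the quaternary centre is set by 1,2-induction, since A(1,3) strain with the C-5 methoxy group holds the side-chain C–H in the ring plane, so CH3 and CH2Ar shield opposite faces and methanol should enter past the methyl group, anti to the larger veratrylmethyl group, which is the (4R) sense, with the (4S) epimer removable by chromatography.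

**Compound list**

1 | 4-bromo-3-methoxyphenol | COc1cc(O)ccc1Br | starting material
2 | (4-bromo-3-methoxyphenoxy)triisopropylsilane | COc1cc(O[Si](C(C)C)(C(C)C)C(C)C)ccc1Br | intermediate
3 | 4,4,5,5-tetramethyl-2-(prop-1-en-2-yl)-1,3,2-dioxaborolane (isopropenyl–Bpin) | CC(=C)B1OC(C)(C)C(C)(C)O1 | starting material
4 | triisopropyl[3-methoxy-4-(prop-1-en-2-yl)phenoxy]silane | COc1cc(O[Si](C(C)C)(C(C)C)C(C)C)ccc1C(C)=C | intermediate
5 | 4-bromo-1,2-dimethoxybenzene (4-bromoveratrole) | COc1ccc(Br)cc1OC | starting material
6 | primary alkylcopper(I) species Cu–CH2–CH(CH3)Ar (bisphosphine on Cu not drawn; same spatial arrangement at the methine as in 7) | COc1cc(O[Si](C(C)C)(C(C)C)C(C)C)ccc1[C@H](C)C[Cu] | intermediate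
7 | triisopropyl{4-[(2R)-1-(3,4-dimethoxyphenyl)propan-2-yl]-3-methoxyphenoxy}silane | COc1cc(O[Si](C(C)C)(C(C)C)C(C)C)ccc1[C@H](C)Cc1ccc(OC)c(OC)c1 | intermediate
8 | caesium 4-[(2R)-1-(3,4-dimethoxyphenyl)propan-2-yl]-3-methoxyphenoxide | COc1cc([O-])ccc1[C@H](C)Cc1ccc(OC)c(OC)c1.[Cs+] | intermediate
9 | 4-{(2R)-2-[4-(allyloxy)-2-methoxyphenyl]propyl}-1,2-dimethoxybenzene | COc1cc(OCC=C)ccc1[C@H](C)Cc1ccc(OC)c(OC)c1 | intermediate
10 | 6-allyl-4-[(2R)-1-(3,4-dimethoxyphenyl)propan-2-yl]-3-methoxycyclohexa-2,4-dien-1-one (both configurations at C-6) | O=C1C=C(OC)C([C@H](C)Cc2ccc(OC)c(OC)c2)=CC1CC=C | intermediate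
11 | 2-allyl-4-[(2R)-1-(3,4-dimethoxyphenyl)propan-2-yl]-5-methoxyphenol | COc1cc(O)c(CC=C)cc1[C@H](C)Cc1ccc(OC)c(OC)c1 | intermediate
12 | acetoxy(phenyl)-λ3-iodanyl ether of phenol 11 | CC(=O)O[I](c1ccccc1)Oc1cc(OC)c([C@H](C)Cc2ccc(OC)c(OC)c2)cc1CC=C | intermediate
13 | (4R)-2-allyl-4-[(2R)-1-(3,4-dimethoxyphenyl)propan-2-yl]-4,5-dimethoxycyclohexa-2,5-dien-1-one | C=CCC1=C[C@](OC)([C@H](C)Cc2ccc(OC)c(OC)c2)C(OC)=CC1=O | target

**Count**

Total steps: 6. Longest linear sequence: 6 steps (from 1).

**Steps most likely to fail**

1. Step 6. The 1,2-induction may be weak, giving poor facial selectivity in the attack of methanol at C-4. Methanol may also attack an ortho carbon, the benzylic proton may be lost to a quinone methide, or the oxidised ring may be captured by the veratrole ring. Fallback: the step is run as a separate-and-recycle loop instead of a single selective pass. It sets out from 11; the unwanted (4S)-epimer of 13 F1 is separated and returned to the phenol by reductive rearomatisation with Zn/AcOH (loss of methanol), coming back to the route at 11 for re-oxidation.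

2. Step 3. Hydrocupration of the hindered, ortho-substituted 2-arylpropene may be slow, so that hydrodebromination of 5 or Heck-type arylation competes, or the enantioselectivity may be low. Fallback: the merged event is split into two separately precedented ones. Setting out from 4, cobalt-catalysed enantioselective anti-Markovnikov hydroboration with pinacolborane gives the primary boronate 2-{(2R)-2-[2-methoxy-4-(triisopropylsilyloxy)phenyl]propyl}-4,4,5,5-tetramethyl-1,3,2-dioxaborolane F2. This is joined to 5 by a B-alkyl Suzuki–Miyaura coupling (Pd(OAc)2, RuPhos, K2CO3, toluene/H2O, 80 °C), coming back at 7.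

3. Step 5. The [3,3] shift may go to the ortho carbon flanked by OMe, or the material may degrade at 190 °C. Fallback: electrophilic substitution plus cross-coupling replaces the sigmatropic shift. Setting out from 7, TBAF gives the phenol 4-[(2R)-1-(3,4-dimethoxyphenyl)propan-2-yl]-3-methoxyphenol F3. NIS in MeCN iodinates the ring carbon ortho to OH and para to OMe to give 4-[(2R)-1-(3,4-dimethoxyphenyl)propan-2-yl]-2-iodo-5-methoxyphenol F4. Stille coupling with allyltributylstannane (Pd(PPh3)4, DMF, 80 °C) comes back at 11.

**Further compounds**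

F1 | step 6 | (4S)-2-allyl-4-[(2R)-1-(3,4-dimethoxyphenyl)propan-2-yl]-4,5-dimethoxycyclohexa-2,5-dien-1-one | C=CCC1=C[C@@](OC)([C@H](C)Cc2ccc(OC)c(OC)c2)C(OC)=CC1=O
F2 | step 3 | 2-{(2R)-2-[2-methoxy-4-(triisopropylsilyloxy)phenyl]propyl}-4,4,5,5-tetramethyl-1,3,2-dioxaborolane | COc1cc(O[Si](C(C)C)(C(C)C)C(C)C)ccc1[C@H](C)CB1OC(C)(C)C(C)(C)O1
F3 | step 5 | 4-[(2R)-1-(3,4-dimethoxyphenyl)propan-2-yl]-3-methoxyphenol | COc1cc(O)ccc1[C@H](C)Cc1ccc(OC)c(OC)c1
F4 | step 5 | 4-[(2R)-1-(3,4-dimethoxyphenyl)propan-2-yl]-2-iodo-5-methoxyphenol | COc1cc(O)c(I)cc1[C@H](C)Cc1ccc(OC)c(OC)c1
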